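**Retrosynthetic overview**

1. The target is reached from the 8-epi carbinol 25 by Mitsunobu esterification (inversion at C8) with the pre-assembled diester acid 38 (built from two Morita–Baylis–Hillman units), then desilylation.
2. 25 is cut at C7–C8 of the ten-membered carbocycle (C1–C10): an intramolecular Cr(II) Barbier allylation in which the 3-(bromomethyl)butenolide of seco aldehyde 23 acts as a polarity-reversed C7 nucleophile towards the C8 aldehyde.
3. Enabling feature: the exocyclic C11=C13 methylene of the γ-lactone ring (O–C6–C7–C11–C12) and the oxygenated C8 of the carbocycle form the homoallylic alcohol array C13=C11–C7–C8–O, with C7 shared by both rings. This is the retron of a carbonyl allylation with allyl transposition.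
4. 23 comes from a linear chain: C8–C10 and C1 from but-3-yn-1-ol (carboalumination; oxirane adds C2–C3), C3 and C6 from two catalytic alkynylations, Z-C4=C5 from methylcuprate syn-addition, and the lactone from Red-Al/I2 then carbonylation.
5. Ring order: γ-lactone (step 11), then oxirane (step 12), then the ten-membered carbocycle (step 17).

Key step: step 17

Remark: germacrane numbering is used for the carbons throughout (C1–C10 ten-membered ring, C11–C13 lactone carbons, C14 on C10, C15 on C4).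

Assumption: the (R,R)-ProPhenol/Me2Zn catalyst is taken to deliver zinc alkynides to the Re face of aldehydes; should the sense be the opposite, the ligand enantiomers of steps 4 and 9 are exchanged.

**Route**

Step 1
Reactants: 1 but-3-yn-1-ol
Product: 2 1-[(but-3-yn-1-yloxy)methyl]-4-methoxybenzene
Conditions: NaH, PMBCl, Bu4NI (cat.), THF/DMF, 0 °C → rt
Reagents that add atoms: 4-methoxybenzyl chloride, COc1ccc(CCl)cc1
Why: Williamson etherification of the primary alkoxide installs a PMB ether on the future C8 oxygen, which can later be removed oxidatively in the presence of an allylic bromide, an oxirane and silyl ethers.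

Step 2
Reactants: 2 1-[(but-3-yn-1-yloxy)methyl]-4-methoxybenzene; 3 oxirane
Product: 6 (3E)-6-[(4-methoxyphenyl)methoxy]-4-methylhex-3-en-1-ol, via alkenyldimethylalane 4 (not isolated), via lithium alkenylalanate 5 (not isolated)
Conditions: Me3Al, Cp2ZrCl2 (cat.), CH2Cl2, 0 °C → rt; volatiles removed; n-BuLi, THF/hexane, −78 → 0 °C; oxirane, 0 °C → rt; aq. HCl
Reagents that add atoms: trimethylaluminium, C[Al](C)C
Why: Negishi carboalumination adds methyl and aluminium syn across the terminal alkyne (methyl to the internal carbon), which fixes the E geometry of C1=C10 with C14, and the derived alanate opens oxirane with retention at the alkenyl carbon to add C2 and C3.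

Step 3
Reactants: 6 (3E)-6-[(4-methoxyphenyl)methoxy]-4-methylhex-3-en-1-ol
Product: 7 (3E)-6-[(4-methoxyphenyl)methoxy]-4-methylhex-3-enal
Conditions: Dess–Martin periodinane, NaHCO3, CH2Cl2, 0 °C; used at once
Reagents that add atoms: none
Why: Buffered Dess–Martin oxidation should give the β,γ-unsaturated aldehyde without moving the alkene into conjugation.

Step 4
Reactants: 7 (3E)-6-[(4-methoxyphenyl)methoxy]-4-methylhex-3-enal; 8 methyl propiolate
Product: 9 methyl (4S,6E)-4-hydroxy-9-[(4-methoxyphenyl)methoxy]-7-methylnon-6-en-2-ynoate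
Conditions: (R,R)-ProPhenol (20 mol %), Me2Zn, Ph3P=O (40 mol %), toluene, 4 °C
Reagents that add atoms: none
Why: Dinuclear zinc–ProPhenol alkynylation should deliver the zinc alkynide of methyl propiolate to the Re face of the aldehyde and set C3 as S under catalyst control.

Step 5
Reactants: 9 methyl (4S,6E)-4-hydroxy-9-[(4-methoxyphenyl)methoxy]-7-methylnon-6-en-2-ynoate
Product: 10 methyl (4S,6E)-4-[(tert-butyldimethylsilyl)oxy]-9-[(4-methoxyphenyl)methoxy]-7-methylnon-6-en-2-ynoate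
Conditions: TBSOTf, 2,6-lutidine, CH2Cl2, −78 °C
Reagents that add atoms: tert-butyldimethylsilyl triflate, CC(C)(C)[Si](C)(C)OS(=O)(=O)C(F)(F)F
Why: Silylation with a non-nucleophilic base protects the C3 hydroxyl without conjugate addition to the ynoate, so that the next step cannot lactonise.

Step 6
Reactants: 10 methyl (4S,6E)-4-[(tert-butyldimethylsilyl)oxy]-9-[(4-methoxyphenyl)methoxy]-7-methylnon-6-en-2-ynoate
Product: 11 methyl (2Z,4S,6E)-4-[(tert-butyldimethylsilyl)oxy]-9-[(4-methoxyphenyl)methoxy]-3,7-dimethylnona-2,6-dienoate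
Conditions: Me2CuLi, THF, −78 °C; MeOH then aq. NH4Cl at −78 °C
Reagents that add atoms: lithium dimethylcuprate, [Li+].C[Cu-]C
Why: Syn carbocupration of the ynoate followed by cold protonation with retention places C15 on C4 and leaves C3 and the ester carbon cis, which is the Z geometry of C4=C5.

Step 7
Reactants: 11 methyl (2Z,4S,6E)-4-[(tert-butyldimethylsilyl)oxy]-9-[(4-methoxyphenyl)methoxy]-3,7-dimethylnona-2,6-dienoate
Product: 12 (2Z,4S,6E)-4-[(tert-butyldimethylsilyl)oxy]-9-[(4-methoxyphenyl)methoxy]-3,7-dimethylnona-2,6-dien-1-ol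
Conditions: DIBAL-H, CH2Cl2, −78 °C; Rochelle salt
Reagents that add atoms: none
Why: 1,2-Reduction of the enoate by DIBAL-H gives the Z-allylic alcohol with the alkene geometry untouched.

Step 8
Reactants: 12 (2Z,4S,6E)-4-[(tert-butyldimethylsilyl)oxy]-9-[(4-methoxyphenyl)methoxy]-3,7-dimethylnona-2,6-dien-1-ol
Product: 13 (2Z,4S,6E)-4-[(tert-butyldimethylsilyl)oxy]-9-[(4-methoxyphenyl)methoxy]-3,7-dimethylnona-2,6-dienal
Conditions: Dess–Martin periodinane, NaHCO3, CH2Cl2, 0 °C
Reagents that add atoms: none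
Why: Buffered Dess–Martin oxidation gives the β,β-disubstituted Z-enal (C6 aldehyde), a class with little drive to isomerise.

Step 9
Reactants: 13 (2Z,4S,6E)-4-[(tert-butyldimethylsilyl)oxy]-9-[(4-methoxyphenyl)methoxy]-3,7-dimethylnona-2,6-dienal; 14 tert-butyldimethyl(prop-2-yn-1-yloxy)silane
Product: 15 (4R,5Z,7S,9E)-1,7-bis[(tert-butyldimethylsilyl)oxy]-12-[(4-methoxyphenyl)methoxy]-6,10-dimethyldodeca-5,9-dien-2-yn-4-ol
Conditions: (S,S)-ProPhenol (20 mol %), Me2Zn, toluene, 4 °C
Reagents that add atoms: none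
Why: The same zinc–ProPhenol alkynylation, for which enals are the best substrates, with the antipodal ligand should add the alkynide to the Si face and set C6 as R under catalyst control.

Step 10
Reactants: 15 (4R,5Z,7S,9E)-1,7-bis[(tert-butyldimethylsilyl)oxy]-12-[(4-methoxyphenyl)methoxy]-6,10-dimethyldodeca-5,9-dien-2-yn-4-ol
Product: 17 (2Z,4R,5Z,7S,9E)-1,7-bis[(tert-butyldimethylsilyl)oxy]-2-iodo-12-[(4-methoxyphenyl)methoxy]-6,10-dimethyldodeca-2,5,9-trien-4-ol, via sodium alkenylaluminate 16 (not isolated)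
Conditions: Red-Al, THF, 0 °C; then I2, THF, −78 → 0 °C
Reagents that add atoms: iodine, II
Why: Alkoxide-directed trans-hydroalumination delivers hydride to C7 and aluminium to C11 through a five-membered oxaluminacycle, and iodinolysis with retention leaves iodine cis to the C6 carbinol as lactonisation requires.

Step 11
Reactants: 17 (2Z,4R,5Z,7S,9E)-1,7-bis[(tert-butyldimethylsilyl)oxy]-2-iodo-12-[(4-methoxyphenyl)methoxy]-6,10-dimethyldodeca-2,5,9-trien-4-ol
Product: 18 (5R)-3-{[(tert-butyldimethylsilyl)oxy]methyl}-5-{(1Z,3S,5E)-3-[(tert-butyldimethylsilyl)oxy]-8-[(4-methoxyphenyl)methoxy]-2,6-dimethylocta-1,5-dien-1-yl}furan-2(5H)-one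
Conditions: PdCl2(PPh3)2 (5 mol %), CO (1 atm), K2CO3, THF, 40 °C
Reagents that add atoms: carbon monoxide, [C-]#[O+]
Why: Palladium-catalysed carbonylative lactonisation (oxidative addition, CO insertion, capture of the acyl-palladium by the cis C6 hydroxyl) closes the γ-lactone and introduces C12 without touching the C6 stereocentre.

Step 12
Reactants: 18 (5R)-3-{[(tert-butyldimethylsilyl)oxy]methyl}-5-{(1Z,3S,5E)-3-[(tert-butyldimethylsilyl)oxy]-8-[(4-methoxyphenyl)methoxy]-2,6-dimethylocta-1,5-dien-1-yl}furan-2(5H)-one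
Product: 19 (5R)-3-{[(tert-butyldimethylsilyl)oxy]methyl}-5-[(1Z,3S)-3-[(tert-butyldimethylsilyl)oxy]-4-{(2R,3R)-3-{2-[(4-methoxyphenyl)methoxy]ethyl}-3-methyloxiran-2-yl}-2-methylbut-1-en-1-yl]furan-2(5H)-one
Conditions: D-fructose-derived Shi ketone (0.5 equiv), Oxone, NaHCO3 (pH about 8), Bu4NHSO4 (cat.), MeCN/dimethoxymethane/aq. Na2EDTA, 0 °C
Reagents that add atoms: potassium peroxymonosulfate (Oxone), [K+].[O-]S(=O)(=O)OO
Why: Shi epoxidation through the spiro transition state of the chiral dioxirane should give the (1R,10R)-oxirane on the only electron-rich E-trisubstituted alkene, the Z-C4=C5 and butenolide alkenes being deactivated by allylic oxygens and the carbonyl, and the low pH sparing the lactone.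

Step 13
Reactants: 19 (5R)-3-{[(tert-butyldimethylsilyl)oxy]methyl}-5-[(1Z,3S)-3-[(tert-butyldimethylsilyl)oxy]-4-{(2R,3R)-3-{2-[(4-methoxyphenyl)methoxy]ethyl}-3-methyloxiran-2-yl}-2-methylbut-1-en-1-yl]furan-2(5H)-one
Product: 20 (5R)-3-(hydroxymethyl)-5-[(1Z,3S)-3-[(tert-butyldimethylsilyl)oxy]-4-{(2R,3R)-3-{2-[(4-methoxyphenyl)methoxy]ethyl}-3-methyloxiran-2-yl}-2-methylbut-1-en-1-yl]furan-2(5H)-one
Conditions: HF·pyridine, pyridine, THF, 0 °C
Reagents that add atoms: none
Why: Buffered fluoride-mediated desilylation removes the unhindered primary allylic silyl ether at C13 much faster than the secondary C3 ether flanked by the C4 quaternary alkene carbon.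

Step 14
Reactants: 20 (5R)-3-(hydroxymethyl)-5-[(1Z,3S)-3-[(tert-butyldimethylsilyl)oxy]-4-{(2R,3R)-3-{2-[(4-methoxyphenyl)methoxy]ethyl}-3-methyloxiran-2-yl}-2-methylbut-1-en-1-yl]furan-2(5H)-one
Product: 21 (5R)-3-(bromomethyl)-5-[(1Z,3S)-3-[(tert-butyldimethylsilyl)oxy]-4-{(2R,3R)-3-{2-[(4-methoxyphenyl)methoxy]ethyl}-3-methyloxiran-2-yl}-2-methylbut-1-en-1-yl]furan-2(5H)-one
Conditions: CBr4, PPh3 (premixed), 2,6-lutidine, CH2Cl2, −20 °C
Reagents that add atoms: carbon tetrabromide, BrC(Br)(Br)Br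
Why: The Appel reaction converts the primary allylic alcohol into the bromide under neutral conditions that the oxirane, the silyl ether and the base-sensitive C6–H should survive.

Step 15
Reactants: 21 (5R)-3-(bromomethyl)-5-[(1Z,3S)-3-[(tert-butyldimethylsilyl)oxy]-4-{(2R,3R)-3-{2-[(4-methoxyphenyl)methoxy]ethyl}-3-methyloxiran-2-yl}-2-methylbut-1-en-1-yl]furan-2(5H)-one
Product: 22 (5R)-3-(bromomethyl)-5-[(1Z,3S)-3-[(tert-butyldimethylsilyl)oxy]-4-[(2R,3R)-3-(2-hydroxyethyl)-3-methyloxiran-2-yl]-2-methylbut-1-en-1-yl]furan-2(5H)-one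
Conditions: DDQ, CH2Cl2/pH 7 buffer, 0 °C
Reagents that add atoms: none
Why: Oxidative PMB cleavage by DDQ under neutral buffered conditions frees the C8 hydroxyl without a nucleophile or base that would attack the allylic bromide.

Step 16
Reactants: 22 (5R)-3-(bromomethyl)-5-[(1Z,3S)-3-[(tert-butyldimethylsilyl)oxy]-4-[(2R,3R)-3-(2-hydroxyethyl)-3-methyloxiran-2-yl]-2-methylbut-1-en-1-yl]furan-2(5H)-one
Product: 23 (5R)-3-(bromomethyl)-5-[(1Z,3S)-3-[(tert-butyldimethylsilyl)oxy]-2-methyl-4-[(2R,3R)-3-methyl-3-(2-oxoethyl)oxiran-2-yl]but-1-en-1-yl]furan-2(5H)-one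
Conditions: Dess–Martin periodinane, NaHCO3, CH2Cl2, 0 °C; filtered through buffered silica and used at once
Reagents that add atoms: none
Why: Buffered Dess–Martin oxidation is the mildest route to the β,γ-epoxy aldehyde, which is not stored because base would open the oxirane by β-elimination.

Step 17
Reactants: 23 (5R)-3-(bromomethyl)-5-[(1Z,3S)-3-[(tert-butyldimethylsilyl)oxy]-2-methyl-4-[(2R,3R)-3-methyl-3-(2-oxoethyl)oxiran-2-yl]but-1-en-1-yl]furan-2(5H)-one
Product: 25 (1R,3S,4Z,6R,7R,8S,10R)-3-[(tert-butyldimethylsilyl)oxy]-1,10-epoxy-8-hydroxygermacra-4,11(13)-dien-12,6-olide, via allylchromium(III) species 24 (not isolated)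
Conditions: CrCl2 (8 equiv), degassed THF/DMF (10:1), rt, syringe-pump addition of 23 to about 2 mM; aq. sodium serinate work-up
Reagents that add atoms: none
Why: Two Cr(II) insert into the C13–Br bond to give the 2-(acyloxycarbonyl)allyl chromium(III) species 24, a polarity-reversed butenolide whose normally electrophilic β-carbon C7 adds through a six-membered cyclic array (Cr–O=C8···C7=C11–C13) to the tethered aldehyde, forming C7–C8 while the alkene moves to the exocyclic C11=C13 position. The closest known reactions are the intramolecular Nozaki–Hiyama–Kishi (Barbier) allylations that close ten-membered germacranolide rings from 2-(bromomethyl)acrylates and the intermolecular metal-mediated additions of 3-(bromomethyl)furan-2(5H)-ones to aldehydes. The ten-membered carbocycle closes in a 10-exo-trig mode at the C8 carbonyl (the oxygen ends outside the ring), the allyl unit reacting SE2′. C7 is controlled by the C6 stereocentre: the aldehyde arm leaves C6 on one face and is expected to reach C7 on the opposite face with a near-antiperiplanar C5–C6–C7–C8 arrangement, giving the trans-fused lactone. C8 is controlled by the chair form of the cyclic array, in which the ring carbon C6 (trans to CH2Cr, an E-crotyl-type unit) and the chain carbon C9 are both pseudo-equatorial, which should give the anti (8S) carbinol. The step needs chemoselectivity for the aldehyde (organochromium reagents leave the lactone, oxirane and silyl ether alone), γ-regioselectivity (enforced by the closed array) and ring closure over chain growth (slow addition to excess CrCl2, helped by the preorganising Z-C4=C5 alkene and trans-oxirane).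

Step 18
Reactants: 26 [(tert-butyldimethylsilyl)oxy]acetaldehyde; 27 tert-butyl acrylate
Product: 28 tert-butyl 4-[(tert-butyldimethylsilyl)oxy]-3-hydroxy-2-methylidenebutanoate (racemic)
Conditions: DABCO (0.5 equiv), neat, rt, sealed
Reagents that add atoms: none
Why: Morita–Baylis–Hillman reaction of the activated α-silyloxy aldehyde with the acrylate builds the five-carbon skeleton of the outer acid; the carbinol centre is removed in the next step.

Step 19
Reactants: 28 tert-butyl 4-[(tert-butyldimethylsilyl)oxy]-3-hydroxy-2-methylidenebutanoate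
Product: 30 tert-butyl (2E)-2-(acetoxymethyl)-4-[(tert-butyldimethylsilyl)oxy]but-2-enoate, via secondary acetate 29 (not isolated)
Conditions: Ac2O, pyridine, DMAP (cat.), CH2Cl2, 0 °C; then DABCO (0.2 equiv), THF, 65 °C
Reagents that add atoms: acetic anhydride, CC(=O)OC(C)=O
Why: Acetylation followed by DABCO-mediated SN2′–SN2′ 1,3-transposition gives the thermodynamically preferred primary allylic acetate with the ester trans to the CH2OTBS group (2E).

Step 20
Reactants: 30 tert-butyl (2E)-2-(acetoxymethyl)-4-[(tert-butyldimethylsilyl)oxy]but-2-enoate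
Product: 32 (2E)-2-(acetoxymethyl)-4-[(tert-butyldimethylsilyl)oxy]but-2-enoic acid, via trimethylsilyl ester 31 (not isolated)
Conditions: TMSOTf, 2,6-lutidine, CH2Cl2, 0 °C → rt; pH 4 aqueous work-up
Reagents that add atoms: none
Why: Silyl triflate-induced loss of isobutene cleaves the tert-butyl ester selectively beside the acetate and the silyl ether, and the labile silyl ester is hydrolysed on work-up.

Step 21
Reactants: 33 acetaldehyde; 27 tert-butyl acrylate
Product: 34 tert-butyl 3-hydroxy-2-methylidenebutanoate (racemic)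
Conditions: DABCO (0.5 equiv), neat, rt, sealed
Reagents that add atoms: none
Why: Morita–Baylis–Hillman reaction gives the skeleton of the inner acid in one step.

Step 22
Reactants: 34 tert-butyl 3-hydroxy-2-methylidenebutanoate
Product: 35 tert-butyl (2Z)-2-(bromomethyl)but-2-enoate
Conditions: NBS, Me2S, CH2Cl2, 0 °C → rt
Reagents that add atoms: N-bromosuccinimide, O=C1CCC(=O)N1Br
Why: Corey–Kim-type activation of the allylic alcohol and SN2′ attack of bromide give the rearranged primary bromide with CH2Br cis to the methyl group (ester trans to methyl), the geometry of the inner acid.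

Step 23
Reactants: 32 (2E)-2-(acetoxymethyl)-4-[(tert-butyldimethylsilyl)oxy]but-2-enoic acid; 35 tert-butyl (2Z)-2-(bromomethyl)but-2-enoate
Product: 36 tert-butyl (2E)-2-({[(2E)-2-(acetoxymethyl)-4-[(tert-butyldimethylsilyl)oxy]but-2-enoyl]oxy}methyl)but-2-enoate
Conditions: Cs2CO3, DMF, 0 °C → rt
Reagents that add atoms: none
Why: SN2 alkylation of the caesium carboxylate at the primary allylic bromide joins the two acid units without an amine or phosphine that could scramble the allylic esters.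

Step 24
Reactants: 36 tert-butyl (2E)-2-({[(2E)-2-(acetoxymethyl)-4-[(tert-butyldimethylsilyl)oxy]but-2-enoyl]oxy}methyl)but-2-enoate
Product: 38 (2E)-2-({[(2E)-2-(acetoxymethyl)-4-[(tert-butyldimethylsilyl)oxy]but-2-enoyl]oxy}methyl)but-2-enoic acid, via trimethylsilyl ester 37 (not isolated)
Conditions: TMSOTf, 2,6-lutidine, CH2Cl2, 0 °C → rt; pH 4 aqueous work-up
Reagents that add atoms: none
Why: The same selective tert-butyl ester cleavage as in step 20 frees the carboxyl group of the complete side chain.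

Step 25
Reactants: 25 (1R,3S,4Z,6R,7R,8S,10R)-3-[(tert-butyldimethylsilyl)oxy]-1,10-epoxy-8-hydroxygermacra-4,11(13)-dien-12,6-olide; 38 (2E)-2-({[(2E)-2-(acetoxymethyl)-4-[(tert-butyldimethylsilyl)oxy]but-2-enoyl]oxy}methyl)but-2-enoic acid
Product: 39 (1R,3S,4Z,6R,7R,8R,10R)-3-[(tert-butyldimethylsilyl)oxy]-1,10-epoxy-8-{[(2E)-2-({[(2E)-2-(acetoxymethyl)-4-[(tert-butyldimethylsilyl)oxy]but-2-enoyl]oxy}methyl)but-2-enoyl]oxy}germacra-4,11(13)-dien-12,6-olide
Conditions: PPh3, DIAD (betaine preformed), toluene/THF, 0 °C → rt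
Reagents that add atoms: none
Why: Mitsunobu esterification displaces the C8 oxyphosphonium group by the carboxylate with inversion (8S to 8R), so esterification and stereochemical correction occur in one step; H7 is gauche to the leaving group, which disfavours elimination towards C7, and preforming the betaine keeps free phosphine away from the allylic esters.

Step 26
Reactants: 39 (1R,3S,4Z,6R,7R,8R,10R)-3-[(tert-butyldimethylsilyl)oxy]-1,10-epoxy-8-{[(2E)-2-({[(2E)-2-(acetoxymethyl)-4-[(tert-butyldimethylsilyl)oxy]but-2-enoyl]oxy}methyl)but-2-enoyl]oxy}germacra-4,11(13)-dien-12,6-olide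
Product: 40 (1R,3S,4Z,6R,7R,8R,10R)-1,10-epoxy-3-hydroxy-8-{[(2E)-2-({[(2E)-2-(acetoxymethyl)-4-hydroxybut-2-enoyl]oxy}methyl)but-2-enoyl]oxy}germacra-4,11(13)-dien-12,6-olide (CNP0193678.1)
Conditions: HF·pyridine, pyridine, THF, 0 °C → rt
Reagents that add atoms: none
Why: Buffered fluoride-mediated desilylation removes both silyl ethers under weakly acidic conditions that should leave the esters, the acetate, the oxirane and the α-methylene lactone intact.

**Compound list**

1 | but-3-yn-1-ol | C#CCCO | starting material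
2 | 1-[(but-3-yn-1-yloxy)methyl]-4-methoxybenzene | C#CCCOCc1ccc(OC)cc1 | intermediate
3 | oxirane | C1CO1 | starting material
4 | {(1E)-4-[(4-methoxyphenyl)methoxy]-2-methylbut-1-en-1-yl}dimethylaluminium | C[Al](C)/C=C(\C)CCOCc1ccc(OC)cc1 | intermediate (not isolated)
5 | lithium butyl(dimethyl){(1E)-4-[(4-methoxyphenyl)methoxy]-2-methylbut-1-en-1-yl}aluminate | [Li+].CCCC[Al-](C)(C)/C=C(\C)CCOCc1ccc(OC)cc1 | intermediate (not isolated)
6 | (3E)-6-[(4-methoxyphenyl)methoxy]-4-methylhex-3-en-1-ol | OCC/C=C(\C)CCOCc1ccc(OC)cc1 | intermediate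
7 | (3E)-6-[(4-methoxyphenyl)methoxy]-4-methylhex-3-enal | O=CC/C=C(\C)CCOCc1ccc(OC)cc1 | intermediate
8 | methyl propiolate | C#CC(=O)OC | starting material
9 | methyl (4S,6E)-4-hydroxy-9-[(4-methoxyphenyl)methoxy]-7-methylnon-6-en-2-ynoate | COC(=O)C#C[C@@H](O)C/C=C(\C)CCOCc1ccc(OC)cc1 | intermediate
10 | methyl (4S,6E)-4-[(tert-butyldimethylsilyl)oxy]-9-[(4-methoxyphenyl)methoxy]-7-methylnon-6-en-2-ynoate | COC(=O)C#C[C@@H](O[Si](C)(C)C(C)(C)C)C/C=C(\C)CCOCc1ccc(OC)cc1 | intermediate
11 | methyl (2Z,4S,6E)-4-[(tert-butyldimethylsilyl)oxy]-9-[(4-methoxyphenyl)methoxy]-3,7-dimethylnona-2,6-dienoate | COC(=O)/C=C(/C)[C@@H](O[Si](C)(C)C(C)(C)C)C/C=C(\C)CCOCc1ccc(OC)cc1 | intermediate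
12 | (2Z,4S,6E)-4-[(tert-butyldimethylsilyl)oxy]-9-[(4-methoxyphenyl)methoxy]-3,7-dimethylnona-2,6-dien-1-ol | OC/C=C(/C)[C@@H](O[Si](C)(C)C(C)(C)C)C/C=C(\C)CCOCc1ccc(OC)cc1 | intermediate
13 | (2Z,4S,6E)-4-[(tert-butyldimethylsilyl)oxy]-9-[(4-methoxyphenyl)methoxy]-3,7-dimethylnona-2,6-dienal | O=C/C=C(/C)[C@@H](O[Si](C)(C)C(C)(C)C)C/C=C(\C)CCOCc1ccc(OC)cc1 | intermediate
14 | tert-butyldimethyl(prop-2-yn-1-yloxy)silane | C#CCO[Si](C)(C)C(C)(C)C | starting material
15 | (4R,5Z,7S,9E)-1,7-bis[(tert-butyldimethylsilyl)oxy]-12-[(4-methoxyphenyl)methoxy]-6,10-dimethyldodeca-5,9-dien-2-yn-4-ol | CC(C)(C)[Si](C)(C)OCC#C[C@H](O)/C=C(/C)[C@@H](O[Si](C)(C)C(C)(C)C)C/C=C(\C)CCOCc1ccc(OC)cc1 | intermediate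
16 | sodium cyclic alkenylaluminate of 15 (2,2-bis(2-methoxyethoxy)-2,5-dihydro-1,2-oxaluminol-2-uide with CH2OTBS on C3 and the dienyl chain on C5) | [Na+].COCCO[Al-]1(OCCOC)O[C@@H](C=C1CO[Si](C)(C)C(C)(C)C)/C=C(/C)[C@@H](O[Si](C)(C)C(C)(C)C)C/C=C(\C)CCOCc1ccc(OC)cc1 | intermediate (not isolated)
17 | (2Z,4R,5Z,7S,9E)-1,7-bis[(tert-butyldimethylsilyl)oxy]-2-iodo-12-[(4-methoxyphenyl)methoxy]-6,10-dimethyldodeca-2,5,9-trien-4-ol | CC(C)(C)[Si](C)(C)OC/C(I)=C/[C@H](O)/C=C(/C)[C@@H](O[Si](C)(C)C(C)(C)C)C/C=C(\C)CCOCc1ccc(OC)cc1 | intermediate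
18 | (5R)-3-{[(tert-butyldimethylsilyl)oxy]methyl}-5-{(1Z,3S,5E)-3-[(tert-butyldimethylsilyl)oxy]-8-[(4-methoxyphenyl)methoxy]-2,6-dimethylocta-1,5-dien-1-yl}furan-2(5H)-one | O=C1O[C@@H](C=C1CO[Si](C)(C)C(C)(C)C)/C=C(/C)[C@@H](O[Si](C)(C)C(C)(C)C)C/C=C(\C)CCOCc1ccc(OC)cc1 | intermediate
19 | (5R)-3-{[(tert-butyldimethylsilyl)oxy]methyl}-5-[(1Z,3S)-3-[(tert-butyldimethylsilyl)oxy]-4-{(2R,3R)-3-{2-[(4-methoxyphenyl)methoxy]ethyl}-3-methyloxiran-2-yl}-2-methylbut-1-en-1-yl]furan-2(5H)-one | O=C1O[C@@H](C=C1CO[Si](C)(C)C(C)(C)C)/C=C(/C)[C@@H](O[Si](C)(C)C(C)(C)C)C[C@H]2O[C@]2(C)CCOCc1ccc(OC)cc1 | intermediate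
20 | (5R)-3-(hydroxymethyl)-5-[(1Z,3S)-3-[(tert-butyldimethylsilyl)oxy]-4-{(2R,3R)-3-{2-[(4-methoxyphenyl)methoxy]ethyl}-3-methyloxiran-2-yl}-2-methylbut-1-en-1-yl]furan-2(5H)-one | O=C1O[C@@H](C=C1CO)/C=C(/C)[C@@H](O[Si](C)(C)C(C)(C)C)C[C@H]2O[C@]2(C)CCOCc1ccc(OC)cc1 | intermediate
21 | (5R)-3-(bromomethyl)-5-[(1Z,3S)-3-[(tert-butyldimethylsilyl)oxy]-4-{(2R,3R)-3-{2-[(4-methoxyphenyl)methoxy]ethyl}-3-methyloxiran-2-yl}-2-methylbut-1-en-1-yl]furan-2(5H)-one | O=C1O[C@@H](C=C1CBr)/C=C(/C)[C@@H](O[Si](C)(C)C(C)(C)C)C[C@H]2O[C@]2(C)CCOCc1ccc(OC)cc1 | intermediate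
22 | (5R)-3-(bromomethyl)-5-[(1Z,3S)-3-[(tert-butyldimethylsilyl)oxy]-4-[(2R,3R)-3-(2-hydroxyethyl)-3-methyloxiran-2-yl]-2-methylbut-1-en-1-yl]furan-2(5H)-one | O=C1O[C@@H](C=C1CBr)/C=C(/C)[C@@H](O[Si](C)(C)C(C)(C)C)C[C@H]2O[C@]2(C)CCO | intermediate
23 | (5R)-3-(bromomethyl)-5-[(1Z,3S)-3-[(tert-butyldimethylsilyl)oxy]-2-methyl-4-[(2R,3R)-3-methyl-3-(2-oxoethyl)oxiran-2-yl]but-1-en-1-yl]furan-2(5H)-one | O=C1O[C@@H](C=C1CBr)/C=C(/C)[C@@H](O[Si](C)(C)C(C)(C)C)C[C@H]2O[C@]2(C)CC=O | intermediate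
24 | dichloro{[(5R)-2-oxo-5-(side chain of 23)-2,5-dihydrofuran-3-yl]methyl}chromium(III) (solvent ligands omitted) | O=C1O[C@@H](C=C1C[Cr](Cl)Cl)/C=C(/C)[C@@H](O[Si](C)(C)C(C)(C)C)C[C@H]2O[C@]2(C)CC=O | intermediate (not isolated)
25 | (1R,3S,4Z,6R,7R,8S,10R)-3-[(tert-butyldimethylsilyl)oxy]-1,10-epoxy-8-hydroxygermacra-4,11(13)-dien-12,6-olide | C=C1C(=O)O[C@@H]2/C=C(/C)[C@@H](O[Si](C)(C)C(C)(C)C)C[C@H]3O[C@]3(C)C[C@H](O)[C@@H]12 | intermediate
26 | [(tert-butyldimethylsilyl)oxy]acetaldehyde | O=CCO[Si](C)(C)C(C)(C)C | starting material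
27 | tert-butyl acrylate | C=CC(=O)OC(C)(C)C | starting material
28 | tert-butyl 4-[(tert-butyldimethylsilyl)oxy]-3-hydroxy-2-methylidenebutanoate (racemic) | C=C(C(=O)OC(C)(C)C)C(O)CO[Si](C)(C)C(C)(C)C | intermediate
29 | tert-butyl 3-acetoxy-4-[(tert-butyldimethylsilyl)oxy]-2-methylidenebutanoate (racemic) | C=C(C(=O)OC(C)(C)C)C(OC(C)=O)CO[Si](C)(C)C(C)(C)C | intermediate (not isolated)
30 | tert-butyl (2E)-2-(acetoxymethyl)-4-[(tert-butyldimethylsilyl)oxy]but-2-enoate | CC(=O)OC/C(=C\CO[Si](C)(C)C(C)(C)C)C(=O)OC(C)(C)C | intermediate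
31 | trimethylsilyl (2E)-2-(acetoxymethyl)-4-[(tert-butyldimethylsilyl)oxy]but-2-enoate | CC(=O)OC/C(=C\CO[Si](C)(C)C(C)(C)C)C(=O)O[Si](C)(C)C | intermediate (not isolated)
32 | (2E)-2-(acetoxymethyl)-4-[(tert-butyldimethylsilyl)oxy]but-2-enoic acid | CC(=O)OC/C(=C\CO[Si](C)(C)C(C)(C)C)C(=O)O | intermediate
33 | acetaldehyde | CC=O | starting material
34 | tert-butyl 3-hydroxy-2-methylidenebutanoate (racemic) | C=C(C(=O)OC(C)(C)C)C(C)O | intermediate
35 | tert-butyl (2Z)-2-(bromomethyl)but-2-enoate | C/C=C(\CBr)C(=O)OC(C)(C)C | intermediate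
36 | tert-butyl (2E)-2-({[(2E)-2-(acetoxymethyl)-4-[(tert-butyldimethylsilyl)oxy]but-2-enoyl]oxy}methyl)but-2-enoate | C/C=C(\COC(=O)/C(=C/CO[Si](C)(C)C(C)(C)C)COC(C)=O)C(=O)OC(C)(C)C | intermediate
37 | trimethylsilyl (2E)-2-({[(2E)-2-(acetoxymethyl)-4-[(tert-butyldimethylsilyl)oxy]but-2-enoyl]oxy}methyl)but-2-enoate | C/C=C(\COC(=O)/C(=C/CO[Si](C)(C)C(C)(C)C)COC(C)=O)C(=O)O[Si](C)(C)C | intermediate (not isolated)
38 | (2E)-2-({[(2E)-2-(acetoxymethyl)-4-[(tert-butyldimethylsilyl)oxy]but-2-enoyl]oxy}methyl)but-2-enoic acid | C/C=C(\COC(=O)/C(=C/CO[Si](C)(C)C(C)(C)C)COC(C)=O)C(=O)O | intermediate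
39 | (1R,3S,4Z,6R,7R,8R,10R)-3-[(tert-butyldimethylsilyl)oxy]-1,10-epoxy-8-{[(2E)-2-({[(2E)-2-(acetoxymethyl)-4-[(tert-butyldimethylsilyl)oxy]but-2-enoyl]oxy}methyl)but-2-enoyl]oxy}germacra-4,11(13)-dien-12,6-olide | C=C1C(=O)O[C@@H]2/C=C(/C)[C@@H](O[Si](C)(C)C(C)(C)C)C[C@H]3O[C@]3(C)C[C@@H](OC(=O)/C(=C/C)COC(=O)/C(=C/CO[Si](C)(C)C(C)(C)C)COC(C)=O)[C@@H]12 | intermediate
40 | (1R,3S,4Z,6R,7R,8R,10R)-1,10-epoxy-3-hydroxy-8-{[(2E)-2-({[(2E)-2-(acetoxymethyl)-4-hydroxybut-2-enoyl]oxy}methyl)but-2-enoyl]oxy}germacra-4,11(13)-dien-12,6-olide (CNP0193678.1) | C=C1C(=O)O[C@@H]2/C=C(/C)[C@@H](O)C[C@H]3O[C@]3(C)C[C@@H](OC(=O)/C(=C/C)COC(=O)/C(=C/CO)COC(C)=O)[C@@H]12 | target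

**Step count and risks**

Total step count: 26. Longest linear sequence: 19 steps (steps 1–17, 25, 26, from but-3-yn-1-ol); the side-chain acid 38 takes 7 steps (18–24).

The three steps most likely to fail:

Step 17 (ring closure). What may go wrong is poor facial selectivity at the aldehyde carbon (a boat instead of the chair array, or attack on the other lactone face), and chain growth between molecules instead of ring closure. The fallback makes the endgame stereoconvergent, so that the closure can be run under whichever allyl-metal conditions (indium in aqueous THF, zinc, samarium diiodide) close the ring best, without regard to the outcome at C8. Setting out from 23, a closure that delivers the 8R carbinol, (1R,3S,4Z,6R,7R,8R,10R)-3-[(tert-butyldimethylsilyl)oxy]-1,10-epoxy-8-hydroxygermacra-4,11(13)-dien-12,6-olide F1, is followed by Yamaguchi esterification of F1 with acid 38 (2,4,6-trichlorobenzoyl chloride, Et3N, then DMAP, toluene, rt). This keeps the C8 configuration and comes back to the route at 39.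

Step 25 (Mitsunobu esterification). What may go wrong is β-elimination of the C8 oxyphosphonium ion towards C9, and capture of triphenylphosphine by the allylic ester units of 38 (SN2′) in place of substitution. The fallback is a phosphine-free, two-stage inversion setting out from 25: triflation (Tf2O, 2,6-lutidine, CH2Cl2, −78 °C) gives the 8S triflate, (1R,3S,4Z,6R,7S,8S,10R)-3-[(tert-butyldimethylsilyl)oxy]-1,10-epoxy-8-[(trifluoromethanesulfonyl)oxy]germacra-4,11(13)-dien-12,6-olide F2. Its displacement by the caesium salt of 38 (Cs2CO3, 18-crown-6, toluene, 0 °C → rt) proceeds with inversion and comes back to the route at 39.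

Step 12 (Shi epoxidation). What may go wrong is base-induced opening or C6 epimerisation of the butenolide in the buffered aqueous medium, and loss of site selectivity among three alkenes. The fallback exchanges the order of oxirane and lactone formation. Setting out from iodide 17, which has no lactone yet, Shi epoxidation under the standard pH 10.5 conditions gives the epoxy iodide (2Z,4R,5Z,7S)-1,7-bis[(tert-butyldimethylsilyl)oxy]-2-iodo-8-{(2R,3R)-3-{2-[(4-methoxyphenyl)methoxy]ethyl}-3-methyloxiran-2-yl}-6-methylocta-2,5-dien-4-ol F3. This is carbonylated as in step 11 (PdCl2(PPh3)2, CO, K2CO3, THF) and comes back to the route at 19.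

Further compounds
F1 | step 17 | (1R,3S,4Z,6R,7R,8R,10R)-3-[(tert-butyldimethylsilyl)oxy]-1,10-epoxy-8-hydroxygermacra-4,11(13)-dien-12,6-olide | C=C1C(=O)O[C@@H]2/C=C(/C)[C@@H](O[Si](C)(C)C(C)(C)C)C[C@H]3O[C@]3(C)C[C@@H](O)[C@@H]12
F2 | step 25 | (1R,3S,4Z,6R,7S,8S,10R)-3-[(tert-butyldimethylsilyl)oxy]-1,10-epoxy-8-[(trifluoromethanesulfonyl)oxy]germacra-4,11(13)-dien-12,6-olide | C=C1C(=O)O[C@@H]2/C=C(/C)[C@@H](O[Si](C)(C)C(C)(C)C)C[C@H]3O[C@]3(C)C[C@H](OS(=O)(=O)C(F)(F)F)[C@@H]12
F3 | step 12 | (2Z,4R,5Z,7S)-1,7-bis[(tert-butyldimethylsilyl)oxy]-2-iodo-8-{(2R,3R)-3-{2-[(4-methoxyphenyl)methoxy]ethyl}-3-methyloxiran-2-yl}-6-methylocta-2,5-dien-4-ol | CC(C)(C)[Si](C)(C)OC/C(I)=C/[C@H](O)/C=C(/C)[C@@H](O[Si](C)(C)C(C)(C)C)C[C@H]1O[C@]1(C)CCOCc1ccc(OC)cc1
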